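**Assumption (one line):** cembrane numbering is used throughout (C1 = lactone β-carbon, C3/C4 = epoxide, C7 = allylic carbinol, C8(19) = exocyclic methylene, C12 = CH–CH3, C13 = free carbinol, C14 = lactone O–CH, C15–C17 = acrylate); both antipodes of the Shi ketone and of Ipc2BOMe are taken as purchasable reagents.

## Retrosynthetic overview

1. Target ⇐ last-step Shi epoxidation (reagent control) of the 3E-olefin of the 14-membered diene-diol lactone; the oxirane is the third ring formed.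
2. Key bond C1–C14: indium turns the enoate β-carbon C1 of a 2-(bromomethyl)enoate (normally an acceptor) into a donor, an ester homoenolate equivalent, which attacks the aldehyde carbon C14 intramolecularly. This closes the 14-membered carbocycle (first ring) and sets C1 and C14; lactonisation in the same flask gives the γ-lactone (second ring).
3. Seco-bromide ⇐ C1–C2 bond (copper-catalysed propiolate alkylation, then hydroalumination/CH2O and Appel bromination) and C9–C10 bond (2-methylallyl alkoxide dianion + primary iodide).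
4. East part C2–C9 ⇐ geraniol (Shi epoxidation with the L-series ketone sets C7; aluminium amide isomerisation gives the 8(19)-methylene carbinol). West part C10–C14 ⇐ Brown (Z)-crotylation of 2,2-dimethoxyacetaldehyde (sets C12 and C13), then hydrozirconation/iodination.

## Route

Step 1
Reactants: 1 2,2-dimethoxyacetaldehyde; 2 cis-but-2-ene
Product: 6 (2R,3S)-1,1-dimethoxy-3-methylpent-4-en-2-ol, via crotylpotassium 3 (not isolated), via crotylborane 4 (not isolated), via borinate 5 (not isolated)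
Conditions: 2, KOtBu, n-BuLi, THF, −78 to −45 °C; (+)-Ipc2BOMe, −78 °C; BF3·OEt2; 1 (anhydrous), −78 °C; then NaOH, H2O2, 0 °C to rt
Reagents that add atoms: none
Why: Brown asymmetric crotylboration, in which the (Z)-crotylborane reacts through a closed chair transition state so that the Z geometry gives the syn methyl/hydroxyl pair and the isopinocampheyl groups of the (−)-α-pinene series direct attack to the Re face of the aldehyde, setting C13 = R and C12 = S.

Step 2
Reactants: 6 (2R,3S)-1,1-dimethoxy-3-methylpent-4-en-2-ol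
Product: 7 triethyl{[(2R,3S)-1,1-dimethoxy-3-methylpent-4-en-2-yl]oxy}silane
Conditions: Et3SiCl, imidazole, CH2Cl2, 0 °C to rt
Reagents that add atoms: chlorotriethylsilane, CC[Si](Cl)(CC)CC
Why: Standard silyl ether formation, which masks the C13 hydroxyl so that it cannot quench the later carbanion or close a tetrahydrofuran onto the iodide.

Step 3
Reactants: 7 triethyl{[(2R,3S)-1,1-dimethoxy-3-methylpent-4-en-2-yl]oxy}silane
Product: 9 triethyl{[(2R,3S)-5-iodo-1,1-dimethoxy-3-methylpentan-2-yl]oxy}silane, via alkylzirconocene 8 (not isolated)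
Conditions: Cp2Zr(H)Cl, CH2Cl2, rt; then I2, 0 °C
Reagents that add atoms: iodine, II
Why: Schwartz hydrozirconation puts zirconium on the terminal carbon of the monosubstituted alkene and iodinolysis of the C–Zr bond gives the primary iodide without touching either stereocentre.

Step 4
Reactants: 10 geraniol
Product: 11 geranyl triethylsilyl ether
Conditions: Et3SiCl, imidazole, CH2Cl2, 0 °C
Reagents that add atoms: chlorotriethylsilane, CC[Si](Cl)(CC)CC
Why: Standard silylation of the primary allylic alcohol, which also deactivates the 2,3-olefin towards the electrophilic oxidant of the next step.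

Step 5
Reactants: 11 geranyl triethylsilyl ether
Product: 12 triethyl{[(2E)-5-[(2S)-3,3-dimethyloxiran-2-yl]-3-methylpent-2-en-1-yl]oxy}silane
Conditions: 1,2:4,5-di-O-isopropylidene-β-L-erythro-2,3-hexodiulo-2,6-pyranose (Shi ketone of the L series, 30 mol%), Oxone (2KHSO5·KHSO4·K2SO4), K2CO3, Bu4NHSO4, Na2B4O7 buffer (pH 10.5), MeCN/(MeO)2CH2/H2O, 0 °C
Reagents that add atoms: potassium peroxymonosulfate (oxidant in Oxone), [K+].[O-]S(=O)(=O)OO
Why: Shi asymmetric epoxidation, in which the chiral dioxirane attacks the more electron-rich distal trisubstituted olefin through a spiro transition state and the L-series ketone delivers oxygen to the face that gives the (S)-epoxide, fixing C7.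

Step 6
Reactants: 12 triethyl{[(2E)-5-[(2S)-3,3-dimethyloxiran-2-yl]-3-methylpent-2-en-1-yl]oxy}silane
Product: 13 (3S,6E)-2,6-dimethyl-8-[(triethylsilyl)oxy]octa-1,6-dien-3-ol
Conditions: Et2AlCl, lithium 2,2,6,6-tetramethylpiperidide, toluene, 0 °C; then aq KNaC4H4O6
Reagents that add atoms: none
Why: Yamamoto epoxide-to-allylic-alcohol isomerisation, in which the aluminium amide binds the epoxide oxygen and removes a methyl proton syn to it, breaking the tertiary C–O bond so that the secondary C7–O bond keeps its S configuration and the 8(19)-methylene is formed.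

Step 7
Reactants: 13 (3S,6E)-2,6-dimethyl-8-[(triethylsilyl)oxy]octa-1,6-dien-3-ol; 9 triethyl{[(2R,3S)-5-iodo-1,1-dimethoxy-3-methylpentan-2-yl]oxy}silane
Product: 16 (2E,6S,11S,12R)-13,13-dimethoxy-3,11-dimethyl-7-methylidene-1,6,12-tris[(triethylsilyl)oxy]tridec-2-ene, via dianion 14 (not isolated), via lithium alkoxide 15 (not isolated)
Conditions: 13 (1.3 equiv), n-BuLi (2.6 equiv), TMEDA, Et2O/hexane, 0 °C to rt; 9, THF, −78 to 0 °C; then Et3SiCl, 0 °C to rt
Reagents that add atoms: chlorotriethylsilane, CC[Si](Cl)(CC)CC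
Why: Alkoxide-directed allylic lithiation followed by SN2 alkylation, in which the C7 lithium alkoxide steers n-BuLi/TMEDA to the neighbouring isopropenyl methyl, the resulting 2-substituted allyl anion has two equivalent CH2 ends so the primary iodide can only give the C9–C10 bond, and the alkoxide is silylated in the same flask with no stereocentre formed or disturbed.

Step 8
Reactants: 16 (2E,6S,11S,12R)-13,13-dimethoxy-3,11-dimethyl-7-methylidene-1,6,12-tris[(triethylsilyl)oxy]tridec-2-ene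
Product: 17 (2E,6S,11S,12R)-13,13-dimethoxy-3,11-dimethyl-7-methylidene-6,12-bis[(triethylsilyl)oxy]tridec-2-en-1-ol
Conditions: pyridinium p-toluenesulfonate (10 mol%), MeOH/CH2Cl2, −10 to 0 °C
Reagents that add atoms: none
Why: Chemoselective acid-catalysed methanolysis, since the unhindered primary allylic silyl ether is cleaved far faster than the two hindered secondary ones and the dimethyl acetal is inert in methanol.

Step 9
Reactants: 17 (2E,6S,11S,12R)-13,13-dimethoxy-3,11-dimethyl-7-methylidene-6,12-bis[(triethylsilyl)oxy]tridec-2-en-1-ol; 18 methyl propiolate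
Product: 21 methyl (5E,9S,14S,15R)-16,16-dimethoxy-6,14-dimethyl-10-methylidene-9,15-bis[(triethylsilyl)oxy]hexadec-5-en-2-ynoate, via mesylate 19 (not isolated), via allylic chloride 20 (not isolated)
Conditions: MsCl, LiCl, 2,4,6-collidine, DMF, 0 °C; then 18, CuI (20 mol%), Bu4NI (10 mol%), K2CO3, DMF, rt
Reagents that add atoms: none
Why: Collington–Meyers chlorination followed by copper-catalysed sp–sp3 coupling of the copper acetylide of 18 with the primary allylic chloride (SN2, linear product, E geometry kept), which makes the C1–C2 bond without touching a stereocentre.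

Step 10
Reactants: 21 methyl (5E,9S,14S,15R)-16,16-dimethoxy-6,14-dimethyl-10-methylidene-9,15-bis[(triethylsilyl)oxy]hexadec-5-en-2-ynoate
Product: 23 methyl (2Z,5E,9S,14S,15R)-2-(hydroxymethyl)-16,16-dimethoxy-6,14-dimethyl-10-methylidene-9,15-bis[(triethylsilyl)oxy]hexadeca-2,5-dienoate, via vinylalane 22 (not isolated)
Conditions: i-Bu2AlH, HMPA, THF, 0 °C; then CH2O (gas), −20 to 0 °C; aq KNaC4H4O6
Reagents that add atoms: formaldehyde, C=O
Why: Conjugate hydroalumination of the ynoate (hydride to C1, aluminium to C15, syn addition) followed by aldol-type capture of the α-aluminoacrylate by formaldehyde gives the Morita–Baylis–Hillman-type 2-(hydroxymethyl)enoate, whose olefin geometry does not matter later because the derived allylmetal equilibrates.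

Step 11
Reactants: 23 methyl (2Z,5E,9S,14S,15R)-2-(hydroxymethyl)-16,16-dimethoxy-6,14-dimethyl-10-methylidene-9,15-bis[(triethylsilyl)oxy]hexadeca-2,5-dienoate
Product: 24 methyl (2E,5E,9S,14S,15R)-2-(bromomethyl)-16,16-dimethoxy-6,14-dimethyl-10-methylidene-9,15-bis[(triethylsilyl)oxy]hexadeca-2,5-dienoate
Conditions: CBr4, PPh3, 2,6-lutidine, CH2Cl2, −20 to 0 °C
Reagents that add atoms: carbon tetrabromide, BrC(Br)(Br)Br
Why: Appel bromination of the primary allylic alcohol under neutral conditions that leave the silyl ethers and the acetal intact.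

Step 12
Reactants: 24 methyl (2E,5E,9S,14S,15R)-2-(bromomethyl)-16,16-dimethoxy-6,14-dimethyl-10-methylidene-9,15-bis[(triethylsilyl)oxy]hexadeca-2,5-dienoate
Product: 28 (1S,3E,7S,12S,13R,14R)-7,13-dihydroxycembra-3,8(19),15(17)-trien-16,14-olide, via hydroxy aldehyde 25 (not isolated), via allylindium 26 (not isolated), via hydroxy ester 27 (not isolated)
Conditions: 1 M H2SO4 (aq)/THF 1:4, rt; then syringe-pump addition to In powder (4 equiv), THF/H2O 1:1, 1 mM final, rt; then p-TsOH·H2O (cat.), CH2Cl2, rt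
Reagents that add atoms: water, O
Why: Indium-mediated Barbier-type intramolecular 2-(alkoxycarbonyl)allylation, in which acid first frees the aldehyde and both hydroxyls, indium insertion into the allylic C–Br bond turns the normally electrophilic enoate β-carbon C1 into a nucleophile (ester homoenolate equivalent) that attacks the aldehyde carbon C14 through a chair transition state with the free C13 hydroxyl chelating indium (13,14-syn, C14 = R) and C1/C14 formed syn (C1 = S), so that acid-catalysed lactonisation gives the cis-fused α-methylene-γ-lactone.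

Step 13
Reactants: 28 (1S,3E,7S,12S,13R,14R)-7,13-dihydroxycembra-3,8(19),15(17)-trien-16,14-olide
Product: 29 (1S,3R,4R,7S,12S,13R,14R)-3,4-epoxy-7,13-dihydroxycembra-8(19),15(17)-dien-16,14-olide (target CNP0124069.2)
Conditions: 1,2:4,5-di-O-isopropylidene-β-D-erythro-2,3-hexodiulo-2,6-pyranose (Shi ketone of the D series, 30 mol%), Oxone (2KHSO5·KHSO4·K2SO4), K2CO3, Bu4NHSO4, Na2B4O7 buffer (pH 10.5), MeCN/(MeO)2CH2/H2O, 0 °C, short reaction time
Reagents that add atoms: potassium peroxymonosulfate (oxidant in Oxone), [K+].[O-]S(=O)(=O)OO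
Why: Shi asymmetric epoxidation, in which the electrophilic dioxirane reacts only with the electron-rich trisubstituted 3E-olefin (the 1,1-disubstituted allylic-alcohol olefin and the electron-poor α-methylene lactone are much slower) and the D-series ketone delivers oxygen to the face that gives the (3R,4R) trans-epoxide.

## Compound list

1 | 2,2-dimethoxyacetaldehyde | COC(OC)C=O | starting material
2 | cis-but-2-ene | C/C=C\C | starting material
3 | (Z)-but-2-en-1-ylpotassium | C/C=C\C[K] | intermediate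
4 | (Z)-but-2-en-1-ylbis(isopinocampheyl)borane, Ipc groups of the (−)-α-pinene series | C/C=C\CB([C@H]1C[C@H]2C[C@@H]([C@@H]1C)C2(C)C)[C@H]1C[C@H]2C[C@@H]([C@@H]1C)C2(C)C | intermediate
5 | bis(isopinocampheyl)borinate ester of 6 | C=C[C@H](C)[C@@H](OB([C@H]1C[C@H]2C[C@@H]([C@@H]1C)C2(C)C)[C@H]1C[C@H]2C[C@@H]([C@@H]1C)C2(C)C)C(OC)OC | intermediate
6 | (2R,3S)-1,1-dimethoxy-3-methylpent-4-en-2-ol | C=C[C@H](C)[C@@H](O)C(OC)OC | intermediate
7 | triethyl{[(2R,3S)-1,1-dimethoxy-3-methylpent-4-en-2-yl]oxy}silane | C=C[C@H](C)[C@@H](O[Si](CC)(CC)CC)C(OC)OC | intermediate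
8 | chlorobis(cyclopentadienyl)[(3S,4R)-5,5-dimethoxy-3-methyl-4-(triethylsilyloxy)pentyl]zirconium (rings drawn σ-bonded) | Cl[Zr](C1C=CC=C1)(C1C=CC=C1)CC[C@H](C)[C@@H](O[Si](CC)(CC)CC)C(OC)OC | intermediate
9 | triethyl{[(2R,3S)-5-iodo-1,1-dimethoxy-3-methylpentan-2-yl]oxy}silane | ICC[C@H](C)[C@@H](O[Si](CC)(CC)CC)C(OC)OC | intermediate
10 | geraniol, (2E)-3,7-dimethylocta-2,6-dien-1-ol | CC(C)=CCC/C(C)=C/CO | starting material
11 | geranyl triethylsilyl ether | CC(C)=CCC/C(C)=C/CO[Si](CC)(CC)CC | intermediate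
12 | triethyl{[(2E)-5-[(2S)-3,3-dimethyloxiran-2-yl]-3-methylpent-2-en-1-yl]oxy}silane | CC1(C)O[C@H]1CC/C(C)=C/CO[Si](CC)(CC)CC | intermediate
13 | (3S,6E)-2,6-dimethyl-8-[(triethylsilyl)oxy]octa-1,6-dien-3-ol | C=C(C)[C@@H](O)CC/C(C)=C/CO[Si](CC)(CC)CC | intermediate
14 | O,C-dilithio derivative of 13 (lithium alkoxide, 2-(lithiomethyl)allyl) | C=C(C[Li])[C@@H](O[Li])CC/C(C)=C/CO[Si](CC)(CC)CC | intermediate
15 | lithium C7-alkoxide of the C9–C10 coupled product | C=C(CCC[C@H](C)[C@@H](O[Si](CC)(CC)CC)C(OC)OC)[C@@H](O[Li])CC/C(C)=C/CO[Si](CC)(CC)CC | intermediate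
16 | (2E,6S,11S,12R)-13,13-dimethoxy-3,11-dimethyl-7-methylidene-1,6,12-tris[(triethylsilyl)oxy]tridec-2-ene | C=C(CCC[C@H](C)[C@@H](O[Si](CC)(CC)CC)C(OC)OC)[C@@H](O[Si](CC)(CC)CC)CC/C(C)=C/CO[Si](CC)(CC)CC | intermediate
17 | (2E,6S,11S,12R)-13,13-dimethoxy-3,11-dimethyl-7-methylidene-6,12-bis[(triethylsilyl)oxy]tridec-2-en-1-ol | C=C(CCC[C@H](C)[C@@H](O[Si](CC)(CC)CC)C(OC)OC)[C@@H](O[Si](CC)(CC)CC)CC/C(C)=C/CO | intermediate
18 | methyl propiolate | C#CC(=O)OC | starting material
19 | methanesulfonate of 17 | C=C(CCC[C@H](C)[C@@H](O[Si](CC)(CC)CC)C(OC)OC)[C@@H](O[Si](CC)(CC)CC)CC/C(C)=C/COS(C)(=O)=O | intermediate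
20 | (2E,6S,11S,12R)-1-chloro-13,13-dimethoxy-3,11-dimethyl-7-methylidene-6,12-bis[(triethylsilyl)oxy]tridec-2-ene | C=C(CCC[C@H](C)[C@@H](O[Si](CC)(CC)CC)C(OC)OC)[C@@H](O[Si](CC)(CC)CC)CC/C(C)=C/CCl | intermediate
21 | methyl (5E,9S,14S,15R)-16,16-dimethoxy-6,14-dimethyl-10-methylidene-9,15-bis[(triethylsilyl)oxy]hexadec-5-en-2-ynoate | C=C(CCC[C@H](C)[C@@H](O[Si](CC)(CC)CC)C(OC)OC)[C@@H](O[Si](CC)(CC)CC)CC/C(C)=C/CC#CC(=O)OC | intermediate
22 | α-(diisobutylalumino)enoate from 21 (H and Al cis) | C=C(CCC[C@H](C)[C@@H](O[Si](CC)(CC)CC)C(OC)OC)[C@@H](O[Si](CC)(CC)CC)CC/C(C)=C/C/C=C(/[Al](CC(C)C)CC(C)C)C(=O)OC | intermediate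
23 | methyl (2Z,5E,9S,14S,15R)-2-(hydroxymethyl)-16,16-dimethoxy-6,14-dimethyl-10-methylidene-9,15-bis[(triethylsilyl)oxy]hexadeca-2,5-dienoate | C=C(CCC[C@H](C)[C@@H](O[Si](CC)(CC)CC)C(OC)OC)[C@@H](O[Si](CC)(CC)CC)CC/C(C)=C/C/C=C(/CO)C(=O)OC | intermediate
24 | methyl (2E,5E,9S,14S,15R)-2-(bromomethyl)-16,16-dimethoxy-6,14-dimethyl-10-methylidene-9,15-bis[(triethylsilyl)oxy]hexadeca-2,5-dienoate | C=C(CCC[C@H](C)[C@@H](O[Si](CC)(CC)CC)C(OC)OC)[C@@H](O[Si](CC)(CC)CC)CC/C(C)=C/C/C=C(/CBr)C(=O)OC | intermediate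
25 | methyl (2E,5E,9S,14S,15R)-2-(bromomethyl)-9,15-dihydroxy-6,14-dimethyl-10-methylidene-16-oxohexadeca-2,5-dienoate | C=C(CCC[C@H](C)[C@@H](O)C=O)[C@@H](O)CC/C(C)=C/C/C=C(/CBr)C(=O)OC | intermediate
26 | allylindium dibromide derived from 25 | C=C(CCC[C@H](C)[C@@H](O)C=O)[C@@H](O)CC/C(C)=C/C/C=C(/C[In](Br)Br)C(=O)OC | intermediate
27 | methyl 2-[(1S,3E,7S,12S,13R,14R)-7,13,14-trihydroxy-4,12-dimethyl-8-methylidenecyclotetradec-3-en-1-yl]prop-2-enoate | C=C1CCC[C@H](C)[C@@H](O)[C@H](O)[C@H](C(=C)C(=O)OC)C/C=C(C)/CC[C@@H]1O | intermediate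
28 | (1S,3E,7S,12S,13R,14R)-7,13-dihydroxycembra-3,8(19),15(17)-trien-16,14-olide | C=C1CCC[C@H](C)[C@@H](O)[C@@H]2OC(=O)C(=C)[C@@H]2C/C=C(C)/CC[C@@H]1O | intermediate
29 | (1S,3R,4R,7S,12S,13R,14R)-3,4-epoxy-7,13-dihydroxycembra-8(19),15(17)-dien-16,14-olide (CNP0124069.2) | C=C1CCC[C@H](C)[C@@H](O)[C@@H]2OC(=O)C(=C)[C@@H]2C[C@H]2O[C@]2(C)CC[C@@H]1O | target

## Step count

Total steps: 13. Longest linear sequence: 10 (steps 4–13 from geraniol; the west line, steps 1–3 then 7–13, is also 10).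

## Three steps most likely to fail, with fallbacks

**Step 7 (dianion alkylation).** The risk is competing metalation next to the allylic silyl ether, or a sluggish alkylation. The fallback makes the C7–C8 bond instead of C9–C10; it sets out from iodide 9 and epoxide 12 and comes back at 16. Iodide 9 is converted with Mg in THF into the Grignard reagent F1, which is coupled with 2,3-dibromopropene (CuI cat.) to give the 2-bromoalkene F2. Epoxide 12 is cleaved with H5IO6 to the aldehyde F3. A CrCl2/NiCl2 (cat.) coupling of F2 with F3 in DMF gives the allylic alcohol F4 as a mixture of C7 epimers. Dess–Martin oxidation gives the enone F5. Reduction with BH3·SMe2 and (R)-tetrahydro-1-methyl-3,3-diphenyl-1H,3H-pyrrolo[1,2-c][1,3,2]oxazaborole gives the (7S)-alcohol F6, whose silylation (Et3SiCl, imidazole) gives 16.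

**Step 12 (ring closure).** The risk is protonolysis of the allylindium or oligomerisation on the metal surface before the 14-membered ring closes. The fallback generates the nucleophile catalytically in solution instead; it sets out from alcohol 23 and comes back at hydroxy ester 27. Alcohol 23 is acetylated (Ac2O, pyridine) to the allylic acetate F7. 1 M H2SO4 in THF frees the dihydroxy aldehyde F8. Slow addition of F8 to Pd(PPh3)4 (5 mol%) and InI in THF/H2O converts the electrophilic π-allylpalladium into an allylindium that closes the ring to 27, which lactonises to 28 as in the main route.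

**Step 13 (last epoxidation).** The risk is that the conformation of the macrocycle overrides the catalyst and gives the wrong epoxide face. The fallback installs the epoxide on the open chain, where there is no ring bias, and carries it through the ring closure; it sets out from alcohol 23 and comes back at target 29. Alcohol 23 is epoxidised with the D-series Shi ketone and Oxone to the epoxy alcohol F9. CBr4/PPh3 gives the epoxy bromide F10. The acetal is removed without aqueous acid (Et3SiOTf, 2,4,6-collidine, CH2Cl2, 0 °C, then H2O) to give the aldehyde F11. The silyl ethers are removed with HF·pyridine buffered with pyridine to give the dihydroxy aldehyde F12. Indium powder in THF/H2O at high dilution closes F12 to the epoxy hydroxy ester F13, which lactonises on treatment with pyridinium p-toluenesulfonate to 29.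

Further compounds
F1 | step 7 | iodo[(3S,4R)-5,5-dimethoxy-3-methyl-4-(triethylsilyloxy)pentyl]magnesium | I[Mg]CC[C@H](C)[C@@H](O[Si](CC)(CC)CC)C(OC)OC
F2 | step 7 | triethyl{[(2R,3S)-7-bromo-1,1-dimethoxy-3-methyloct-7-en-2-yl]oxy}silane | C=C(Br)CCC[C@H](C)[C@@H](O[Si](CC)(CC)CC)C(OC)OC
F3 | step 7 | (4E)-4-methyl-6-[(triethylsilyl)oxy]hex-4-enal | O=CCC/C(C)=C/CO[Si](CC)(CC)CC
F4 | step 7 | (2E,6RS,11S,12R)-13,13-dimethoxy-3,11-dimethyl-7-methylidene-1,12-bis[(triethylsilyl)oxy]tridec-2-en-6-ol | C=C(CCC[C@H](C)[C@@H](O[Si](CC)(CC)CC)C(OC)OC)C(O)CC/C(C)=C/CO[Si](CC)(CC)CC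
F5 | step 7 | (2E,11S,12R)-13,13-dimethoxy-3,11-dimethyl-7-methylidene-1,12-bis[(triethylsilyl)oxy]tridec-2-en-6-one | C=C(CCC[C@H](C)[C@@H](O[Si](CC)(CC)CC)C(OC)OC)C(=O)CC/C(C)=C/CO[Si](CC)(CC)CC
F6 | step 7 | (2E,6S,11S,12R)-13,13-dimethoxy-3,11-dimethyl-7-methylidene-1,12-bis[(triethylsilyl)oxy]tridec-2-en-6-ol | C=C(CCC[C@H](C)[C@@H](O[Si](CC)(CC)CC)C(OC)OC)[C@@H](O)CC/C(C)=C/CO[Si](CC)(CC)CC
F7 | step 12 | methyl (2Z,5E,9S,14S,15R)-2-(acetoxymethyl)-16,16-dimethoxy-6,14-dimethyl-10-methylidene-9,15-bis[(triethylsilyl)oxy]hexadeca-2,5-dienoate | C=C(CCC[C@H](C)[C@@H](O[Si](CC)(CC)CC)C(OC)OC)[C@@H](O[Si](CC)(CC)CC)CC/C(C)=C/C/C=C(/COC(C)=O)C(=O)OC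
F8 | step 12 | methyl (2Z,5E,9S,14S,15R)-2-(acetoxymethyl)-9,15-dihydroxy-6,14-dimethyl-10-methylidene-16-oxohexadeca-2,5-dienoate | C=C(CCC[C@H](C)[C@@H](O)C=O)[C@@H](O)CC/C(C)=C/C/C=C(/COC(C)=O)C(=O)OC
F9 | step 13 | methyl (2Z,5R,6R,9S,14S,15R)-5,6-epoxy-2-(hydroxymethyl)-16,16-dimethoxy-6,14-dimethyl-10-methylidene-9,15-bis[(triethylsilyl)oxy]hexadec-2-enoate | C=C(CCC[C@H](C)[C@@H](O[Si](CC)(CC)CC)C(OC)OC)[C@@H](O[Si](CC)(CC)CC)CC[C@@]1(C)O[C@@H]1C/C=C(/CO)C(=O)OC
F10 | step 13 | methyl (2E,5R,6R,9S,14S,15R)-2-(bromomethyl)-5,6-epoxy-16,16-dimethoxy-6,14-dimethyl-10-methylidene-9,15-bis[(triethylsilyl)oxy]hexadec-2-enoate | C=C(CCC[C@H](C)[C@@H](O[Si](CC)(CC)CC)C(OC)OC)[C@@H](O[Si](CC)(CC)CC)CC[C@@]1(C)O[C@@H]1C/C=C(/CBr)C(=O)OC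
F11 | step 13 | methyl (2E,5R,6R,9S,14S,15R)-2-(bromomethyl)-5,6-epoxy-6,14-dimethyl-10-methylidene-16-oxo-9,15-bis[(triethylsilyl)oxy]hexadec-2-enoate | C=C(CCC[C@H](C)[C@@H](O[Si](CC)(CC)CC)C=O)[C@@H](O[Si](CC)(CC)CC)CC[C@@]1(C)O[C@@H]1C/C=C(/CBr)C(=O)OC
F12 | step 13 | methyl (2E,5R,6R,9S,14S,15R)-2-(bromomethyl)-5,6-epoxy-9,15-dihydroxy-6,14-dimethyl-10-methylidene-16-oxohexadec-2-enoate | C=C(CCC[C@H](C)[C@@H](O)C=O)[C@@H](O)CC[C@@]1(C)O[C@@H]1C/C=C(/CBr)C(=O)OC
F13 | step 13 | methyl 2-[(1S,3R,4R,7S,12S,13R,14R)-3,4-epoxy-7,13,14-trihydroxy-4,12-dimethyl-8-methylidenecyclotetradecyl]prop-2-enoate | C=C1CCC[C@H](C)[C@@H](O)[C@H](O)[C@H](C(=C)C(=O)OC)C[C@H]2O[C@]2(C)CC[C@@H]1O
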